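The route rests on opening the dihydrofuran at C2–O1 and removing the hydroxymethyl carbon C9 from C3, which reduces the core to an (E)-ortho-hydroxystilbene. One operation, an interrupted asymmetric Prins reaction with formaldehyde, should rebuild C3–C9 and C2–O1, close the five-membered ring and set both stereocentres (2R,3S, trans). It exploits C2 being benzylic to ring A, para to that ring's oxygen, so that a cation formed there is well stabilised and lies within reach of the ring B phenol. The precursor is the stilbene with ring A capped as a triisopropylsilyl ether and ring B carrying the free phenol, the C7 methoxy group and a C5 bromine as later coupling handle.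

Key step: step 7

Assumption: the iIDP acid is prepared separately by the standard route from its 3,3'-disubstituted BINOL and is not counted in the steps; the enantiomer that delivers the (2R,3S) series is the one used.

Step 1
Reactants: 1 vanillin (4-hydroxy-3-methoxybenzaldehyde)
Product: 2 3-methoxy-4-(triisopropylsilyloxy)benzaldehyde
Conditions: TIPSCl, imidazole, DMF, rt
Reagents that add atoms: chlorotriisopropylsilane (TIPSCl), CC(C)[Si](Cl)(C(C)C)C(C)C
Why: Imidazole-mediated O-silylation of the only hydroxyl group; the bulky aryl triisopropylsilyl ether is chosen because it should survive hydride, the olefination bases, zinc iodide, the Brønsted acid of step 7 and the hot amine base of step 10.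

Step 2
Reactants: 2 3-methoxy-4-(triisopropylsilyloxy)benzaldehyde
Product: 3 [3-methoxy-4-(triisopropylsilyloxy)phenyl]methanol
Conditions: NaBH4, MeOH/THF, 0 °C
Reagents that add atoms: none
Why: Borohydride reduction of an aryl aldehyde to the benzylic alcohol, brief and cold so that the hindered aryl silyl ether is not touched.

Step 3
Reactants: 3 [3-methoxy-4-(triisopropylsilyloxy)phenyl]methanol
Product: 5 diethyl [3-methoxy-4-(triisopropylsilyloxy)benzyl]phosphonate, via mixed phosphite 4 (not isolated)
Conditions: ZnI2 (1.5 equiv), P(OEt)3 (3 equiv), THF, reflux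
Reagents that add atoms: triethyl phosphite, CCOP(OCC)OCC
Why: One-flask zinc-iodide-mediated phosphonylation of a benzylic alcohol, a Michaelis–Arbuzov-type process in which ester exchange gives mixed phosphite 4 and ZnI2 then promotes its rearrangement to the phosphonate, a process that electron-rich benzylic alcohols undergo most readily.

Step 4
Reactants: 6 5-bromo-2-hydroxy-3-methoxybenzaldehyde (5-bromo-o-vanillin)
Product: 7 2-(allyloxy)-5-bromo-3-methoxybenzaldehyde
Conditions: allyl bromide, K2CO3, DMF, rt
Reagents that add atoms: allyl bromide, C=CCBr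
Why: Williamson O-allylation of the only acidic OH; the allyl ether withstands the olefination base and can later be removed under neutral conditions that spare the silyl ether, the aryl bromide and the hydroxystilbene.

Step 5
Reactants: 5 diethyl [3-methoxy-4-(triisopropylsilyloxy)benzyl]phosphonate; 7 2-(allyloxy)-5-bromo-3-methoxybenzaldehyde
Product: 8 (E)-1-(allyloxy)-4-bromo-2-methoxy-6-[2-(3-methoxy-4-triisopropylsilyloxyphenyl)vinyl]benzene
Conditions: NaH, 15-crown-5 (cat.), THF, 0 °C → rt
Reagents that add atoms: none
Why: Horner–Wadsworth–Emmons olefination of a non-enolisable aryl aldehyde with the anion of a benzylic phosphonate, whose reversible addition and elimination should deliver the (E)-stilbene.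

Step 6
Reactants: 8 (E)-1-(allyloxy)-4-bromo-2-methoxy-6-[2-(3-methoxy-4-triisopropylsilyloxyphenyl)vinyl]benzene
Product: 9 (E)-4-bromo-2-methoxy-6-[2-(3-methoxy-4-triisopropylsilyloxyphenyl)vinyl]phenol
Conditions: Pd(PPh3)4 (3 mol%), morpholine, THF, rt
Reagents that add atoms: none
Why: Tsuji–Trost-type deallylation in which zerovalent palladium transfers the allyl group of the aryl ether to morpholine at room temperature, where insertion into the electron-rich C–Br bond is too slow to compete, so the phenol is freed last and without acid or strong base.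

Step 7
Reactants: 9 (E)-4-bromo-2-methoxy-6-[2-(3-methoxy-4-triisopropylsilyloxyphenyl)vinyl]phenol; 10 formaldehyde (supplied as paraformaldehyde)
Product: 12 [(2R,3S)-5-bromo-7-methoxy-2-(3-methoxy-4-triisopropylsilyloxyphenyl)-2,3-dihydro-1-benzofuran-3-yl]methanol (trans), via C2 benzylic cation 11 (not isolated)
Conditions: (CH2O)n (1.2 equiv), iIDP acid [HN{P(=O)(O2Ar*)}{P(=NSO2CF3)(O2Ar*)}, O2Ar* = 3,3'-bis(perfluoro-2-naphthyl)-1,1'-binaphthalene-2,2'-diolate] (5 mol%, both binaphthyl units of the handedness that gives 12), CHCl3/cyclohexane, 0 °C → rt; Et3N, then aq. NaHCO3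
Reagents that add atoms: paraformaldehyde as the source of formaldehyde 10, C=O
Why: Proposed new method: the chiral acid protonates formaldehyde 10 inside its anion pocket and the stilbene attacks it through C3, since only that direction puts the charge at C2 as cation 11, delocalised into ring A up to the para silyloxy oxygen, whereas attack through C2 would leave a cation beside ring B that has one ortho hydroxyl as donor and is inductively destabilised by the meta bromine and meta methoxy groups. The closest known reaction type is the catalytic asymmetric intermolecular Prins reaction of aryl olefins with paraformaldehyde under confined imino-imidodiphosphate acids, in which a second formaldehyde intercepts the cation to give a 1,3-dioxane; here the ring B phenol, held five atoms from C2, should trap it first. The ring closes by cation capture, 5-exo-trig with respect to the C2=C(ring A) bond of the quinone-methide resonance form of 11 (a concerted addition of the phenol across the stilbene π bond would be a disfavoured 5-endo-trig process, so the stepwise order C3–C9 then C2–O1 matters). C3 (S) is set by the catalyst, which exposes one face of C3 to the bound aldehyde, and C2 (R) by the substrate, the planar cation closing from the rotamer that places ring A opposite to the new CH2OH group, which gives the trans and also thermodynamically preferred ring. The step needs regioselectivity, enantiofacial selectivity and trans closure, secured in turn by the donor bias of ring A over bromine-bearing ring B, by the catalyst pocket and by steric avoidance in the closure; hydroxymethylation at oxygen or on the rings is held back by the silyl cap on ring A, by the substituents at both ortho positions and the para position of the ring B phenol (C7 methoxy, C3a, C5 bromine) and by keeping formaldehyde near one equivalent, and any hemiformal on the new alcohol is cleaved in the bicarbonate work-up.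

Step 8
Reactants: 13 3,5-dihydroxybenzaldehyde
Product: 14 3,5-bis(triisopropylsilyloxy)benzaldehyde
Conditions: TIPSCl (2.2 equiv), imidazole, DMF, rt
Reagents that add atoms: chlorotriisopropylsilane (TIPSCl), CC(C)[Si](Cl)(C(C)C)C(C)C
Why: Imidazole-mediated silylation of both phenols, giving the same robust silyl ether as on ring A so that one fluoride treatment clears all three at the end.

Step 9
Reactants: 14 3,5-bis(triisopropylsilyloxy)benzaldehyde
Product: 15 3,5-bis(triisopropylsilyloxy)styrene
Conditions: MePPh3Br, KOtBu, THF, 0 °C → rt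
Reagents that add atoms: methyltriphenylphosphonium bromide, C[P+](c1ccccc1)(c1ccccc1)c1ccccc1.[Br-]
Why: Wittig methylenation of a non-enolisable aryl aldehyde with the unstabilised ylide made in the flask, conditions the hindered aryl silyl ethers should tolerate.

Step 10
Reactants: 12 [(2R,3S)-5-bromo-7-methoxy-2-(3-methoxy-4-triisopropylsilyloxyphenyl)-2,3-dihydro-1-benzofuran-3-yl]methanol; 15 3,5-bis(triisopropylsilyloxy)styrene
Product: 16 [(2R,3S)-5-{(E)-2-[3,5-bis(triisopropylsilyloxy)phenyl]vinyl}-7-methoxy-2-(3-methoxy-4-triisopropylsilyloxyphenyl)-2,3-dihydro-1-benzofuran-3-yl]methanol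
Conditions: Pd(OAc)2 (5 mol%), P(o-tol)3 (10 mol%), Et3N, DMF, 100 °C
Reagents that add atoms: none
Why: Mizoroki–Heck reaction in which zerovalent palladium inserts into the C5–Br bond, the aryl group adds to the terminal styrene carbon and syn β-hydride elimination gives the (E)-stilbene; the second olefin is introduced only now so that it never competes in step 7, and with no acid and no free para phenol present the free alcohol and both stereocentres should be unaffected.

Step 11
Reactants: 16 [(2R,3S)-5-{(E)-2-[3,5-bis(triisopropylsilyloxy)phenyl]vinyl}-7-methoxy-2-(3-methoxy-4-triisopropylsilyloxyphenyl)-2,3-dihydro-1-benzofuran-3-yl]methanol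
Product: 17 gnetofuran A, 5-{(E)-2-[(2R,3S)-2-(4-hydroxy-3-methoxyphenyl)-3-(hydroxymethyl)-7-methoxy-2,3-dihydro-1-benzofuran-5-yl]vinyl}benzene-1,3-diol
Conditions: Bu4NF (3.3 equiv), AcOH (3.3 equiv), THF, 0 °C → rt
Reagents that add atoms: none
Why: Fluoride-induced cleavage of the three aryl silyl ethers, driven by Si–F bond formation and buffered with acetic acid so that the freed ring A phenol stays protonated and cannot open C2–O1 through a para-quinone methide.

Compound list
1 | vanillin (4-hydroxy-3-methoxybenzaldehyde) | COc1cc(C=O)ccc1O | starting material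
2 | 3-methoxy-4-(triisopropylsilyloxy)benzaldehyde | COc1cc(C=O)ccc1O[Si](C(C)C)(C(C)C)C(C)C | intermediate
3 | [3-methoxy-4-(triisopropylsilyloxy)phenyl]methanol | COc1cc(CO)ccc1O[Si](C(C)C)(C(C)C)C(C)C | intermediate
4 | diethyl 3-methoxy-4-(triisopropylsilyloxy)benzyl phosphite (mixed phosphite, not isolated) | CCOP(OCC)OCc1ccc(O[Si](C(C)C)(C(C)C)C(C)C)c(OC)c1 | intermediate
5 | diethyl [3-methoxy-4-(triisopropylsilyloxy)benzyl]phosphonate | CCOP(=O)(OCC)Cc1ccc(O[Si](C(C)C)(C(C)C)C(C)C)c(OC)c1 | intermediate
6 | 5-bromo-2-hydroxy-3-methoxybenzaldehyde (5-bromo-o-vanillin) | O=Cc1cc(Br)cc(OC)c1O | starting material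
7 | 2-(allyloxy)-5-bromo-3-methoxybenzaldehyde | C=CCOc1c(C=O)cc(Br)cc1OC | intermediate
8 | (E)-1-(allyloxy)-4-bromo-2-methoxy-6-[2-(3-methoxy-4-triisopropylsilyloxyphenyl)vinyl]benzene | COc1cc(/C=C/c2cc(Br)cc(OC)c2OCC=C)ccc1O[Si](C(C)C)(C(C)C)C(C)C | intermediate
9 | (E)-4-bromo-2-methoxy-6-[2-(3-methoxy-4-triisopropylsilyloxyphenyl)vinyl]phenol | COc1cc(/C=C/c2cc(Br)cc(OC)c2O)ccc1O[Si](C(C)C)(C(C)C)C(C)C | intermediate
10 | formaldehyde (supplied as paraformaldehyde) | C=O | starting material
11 | 2-(5-bromo-2-hydroxy-3-methoxyphenyl)-3-hydroxy-1-(3-methoxy-4-triisopropylsilyloxyphenyl)propan-1-ylium, the C2 benzylic cation with C3 configured as in 12 (not isolated) | COc1cc([CH+][C@H](CO)c2cc(Br)cc(OC)c2O)ccc1O[Si](C(C)C)(C(C)C)C(C)C | intermediate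
12 | [(2R,3S)-5-bromo-7-methoxy-2-(3-methoxy-4-triisopropylsilyloxyphenyl)-2,3-dihydro-1-benzofuran-3-yl]methanol (trans) | COc1cc([C@@H]2Oc3c(OC)cc(Br)cc3[C@H]2CO)ccc1O[Si](C(C)C)(C(C)C)C(C)C | intermediate
13 | 3,5-dihydroxybenzaldehyde | O=Cc1cc(O)cc(O)c1 | starting material
14 | 3,5-bis(triisopropylsilyloxy)benzaldehyde | O=Cc1cc(O[Si](C(C)C)(C(C)C)C(C)C)cc(O[Si](C(C)C)(C(C)C)C(C)C)c1 | intermediate
15 | 3,5-bis(triisopropylsilyloxy)styrene | C=Cc1cc(O[Si](C(C)C)(C(C)C)C(C)C)cc(O[Si](C(C)C)(C(C)C)C(C)C)c1 | intermediate
16 | [(2R,3S)-5-{(E)-2-[3,5-bis(triisopropylsilyloxy)phenyl]vinyl}-7-methoxy-2-(3-methoxy-4-triisopropylsilyloxyphenyl)-2,3-dihydro-1-benzofuran-3-yl]methanol | COc1cc([C@@H]2Oc3c(OC)cc(/C=C/c4cc(O[Si](C(C)C)(C(C)C)C(C)C)cc(O[Si](C(C)C)(C(C)C)C(C)C)c4)cc3[C@H]2CO)ccc1O[Si](C(C)C)(C(C)C)C(C)C | intermediate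
17 | gnetofuran A, (2R,3S)-trans | COc1cc([C@@H]2Oc3c(OC)cc(/C=C/c4cc(O)cc(O)c4)cc3[C@H]2CO)ccc1O | target

Total step count: 11. Longest linear sequence: 8 steps (steps 1, 2, 3, 5, 6, 7, 10 and 11, from vanillin).

Steps most likely to fail

Step 7 (proposed new method). Several processes could defeat it:
- bond formation through C2 instead of C3;
- plain protonation of the stilbene and phenol capture without uptake of formaldehyde;
- O-hydroxymethylation of the phenol and closure through an aryloxymethyl cation;
- interception of cation 11 by a second formaldehyde;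
- weak facial discrimination, because the stilbene is bulkier than the aryl olefins a confined pocket normally accepts.

The fallback uses known chemistry, sets out from aldehyde 7 (with aldehyde 2 as second component) and returns at 12, so that steps 3, 5 and 6 are no longer needed. Aldehyde 7 is homologated by Wittig reaction with MeOCH2PPh3Cl and KOtBu to the enol ether 1-(allyloxy)-4-bromo-2-methoxy-6-(2-methoxyvinyl)benzene F1. Hydrolysis with aqueous HCl in THF gives 2-[2-(allyloxy)-5-bromo-3-methoxyphenyl]acetaldehyde F2, and Pinnick oxidation (NaClO2, NaH2PO4, 2-methyl-2-butene) gives 2-[2-(allyloxy)-5-bromo-3-methoxyphenyl]acetic acid F3. Pivaloyl chloride and Et3N convert the acid into its mixed pivalic anhydride F4, which acylates (R)-4-benzyl-2-oxazolidinone in the presence of LiCl to give the imide (R)-3-{2-[2-(allyloxy)-5-bromo-3-methoxyphenyl]acetyl}-4-benzyloxazolidin-2-one F5. Its dibutylboron Z-enolate (Bu2BOTf, iPr2NEt, CH2Cl2, −78 °C) should add to aldehyde 2 in an Evans syn-aldol reaction to give the (2R,3R)-aldol adduct F6, in which the auxiliary fixes the carbon that becomes C3. LiBH4 removes the auxiliary to give (1R,2S)-2-[2-(allyloxy)-5-bromo-3-methoxyphenyl]-1-(3-methoxy-4-triisopropylsilyloxyphenyl)propane-1,3-diol F7. Deallylation as in step 6 gives the phenol diol (1R,2S)-2-(5-bromo-2-hydroxy-3-methoxyphenyl)-1-(3-methoxy-4-triisopropylsilyloxyphenyl)propane-1,3-diol F8. Catalytic camphorsulfonic acid in CH2Cl2 at 0 °C ionises its benzylic alcohol to cation 11, which should close to the trans ring and give 12.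

Step 10. The electron-rich aryl bromide may undergo oxidative addition too slowly, with loss of active palladium, and insertion into the electron-rich styrene may be poorly regioselective, giving the 1,1-diarylethene beside the stilbene. The fallback sets out from aldehyde 14 and returns at 16. Boron-Wittig olefination of 14 with CH2(Bpin)2 and lithium 2,2,6,6-tetramethylpiperidide (THF, −78 °C → rt) gives (E)-2-[3,5-bis(triisopropylsilyloxy)styryl]-4,4,5,5-tetramethyl-1,3,2-dioxaborolane F9. Suzuki–Miyaura coupling of this boronate with bromide 12 (PdCl2(dppf), K3PO4, dioxane/H2O, 70 °C) forms the aryl–vinyl bond with the olefin geometry fixed beforehand and gives 16.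

Step 3. Ionisation of the very electron-rich benzylic position under ZnI2 may lead to self-alkylation of the arene or to loss of the silyl ether before phosphorus is attached. The fallback sets out from alcohol 3 and returns at 5. PBr3 (CH2Cl2, 0 °C) converts the alcohol into 4-(bromomethyl)-2-methoxy-1-(triisopropylsilyloxy)benzene F10, and this bromide is heated in neat P(OEt)3 at 120 °C, where a Michaelis–Arbuzov reaction by direct displacement gives 5.

Further compounds
F1 | step 7 | 1-(allyloxy)-4-bromo-2-methoxy-6-(2-methoxyvinyl)benzene (E/Z mixture) | COC=Cc1cc(Br)cc(OC)c1OCC=C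
F2 | step 7 | 2-[2-(allyloxy)-5-bromo-3-methoxyphenyl]acetaldehyde | O=CCc1cc(Br)cc(OC)c1OCC=C
F3 | step 7 | 2-[2-(allyloxy)-5-bromo-3-methoxyphenyl]acetic acid | OC(=O)Cc1cc(Br)cc(OC)c1OCC=C
F4 | step 7 | 2-[2-(allyloxy)-5-bromo-3-methoxyphenyl]acetic pivalic anhydride | CC(C)(C)C(=O)OC(=O)Cc1cc(Br)cc(OC)c1OCC=C
F5 | step 7 | (R)-3-{2-[2-(allyloxy)-5-bromo-3-methoxyphenyl]acetyl}-4-benzyloxazolidin-2-one | O=C(Cc1cc(Br)cc(OC)c1OCC=C)N1C(=O)OC[C@H]1Cc1ccccc1
F6 | step 7 | (R)-3-[(2R,3R)-2-[2-(allyloxy)-5-bromo-3-methoxyphenyl]-3-hydroxy-3-(3-methoxy-4-triisopropylsilyloxyphenyl)propanoyl]-4-benzyloxazolidin-2-one | O=C(N1C(=O)OC[C@H]1Cc1ccccc1)[C@H](c1cc(Br)cc(OC)c1OCC=C)[C@@H](O)c1ccc(O[Si](C(C)C)(C(C)C)C(C)C)c(OC)c1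
F7 | step 7 | (1R,2S)-2-[2-(allyloxy)-5-bromo-3-methoxyphenyl]-1-(3-methoxy-4-triisopropylsilyloxyphenyl)propane-1,3-diol | OC[C@H](c1cc(Br)cc(OC)c1OCC=C)[C@@H](O)c1ccc(O[Si](C(C)C)(C(C)C)C(C)C)c(OC)c1
F8 | step 7 | (1R,2S)-2-(5-bromo-2-hydroxy-3-methoxyphenyl)-1-(3-methoxy-4-triisopropylsilyloxyphenyl)propane-1,3-diol | OC[C@H](c1cc(Br)cc(OC)c1O)[C@@H](O)c1ccc(O[Si](C(C)C)(C(C)C)C(C)C)c(OC)c1
F9 | step 10 | (E)-2-[3,5-bis(triisopropylsilyloxy)styryl]-4,4,5,5-tetramethyl-1,3,2-dioxaborolane | CC(C)[Si](Oc1cc(/C=C/B2OC(C)(C)C(C)(C)O2)cc(O[Si](C(C)C)(C(C)C)C(C)C)c1)(C(C)C)C(C)C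
F10 | step 3 | 4-(bromomethyl)-2-methoxy-1-(triisopropylsilyloxy)benzene | COc1cc(CBr)ccc1O[Si](C(C)C)(C(C)C)C(C)C
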